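A catalyst charged at 4.9 mM cannot hold 0.49 M of substrate at once, so each catalyst has to go round about 100 times, and the whole problem is how long one round takes.

all flasks: free catalyst 4.9 mM
- Thursday's: substrate 0.49 M; reagent 1.47 M (fed, over 24.0 min); time 30 min; a stirred flask in which reagent is dosed at a steady rate over 24.0 min without added volume, worked up at 30 min
- Sunday's: substrate 0.49 M (fed, over 24.0 min); reagent 1.47 M; time 30 min; a stirred flask in which substrate is dosed at a steady rate over 24.0 min without added volume, worked up at 30 min
- Saturday's: substrate 0.49 M; reagent 1.47 M; time 30 min; everything together in a closed stirred flask, run for 30 min
- Monday's: substrate 0.49 M; reagent 1.47 M; a single well-mixed tank run continuously and read at steady state, 30 min in it on average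

    substrate + free catalyst → catalyst intermediate A (k1 = 1.1 M⁻¹ s⁻¹)
    catalyst intermediate B ⇌ free catalyst + product (K2 = 0.27 M, k2 = 0.31 s⁻¹)
    reagent + catalyst intermediate A → catalyst intermediate B (k3 = 0.18 M⁻¹ s⁻¹)

1. the set-up with the highest amount of product at the outlet or at the end, in percent of the substrate put in ("none" if the first two lie within 2 percentage points) (Thursday's / Sunday's / Saturday's / Monday's / none)
2. amount of product at the outlet or at the end, in percent of the substrate put in, Thursday's
3. amount of product at the outlet or at the end, in percent of the substrate put in, Sunday's
4. amount of product at the outlet or at the end, in percent of the substrate put in, Saturday's
5. amount of product at the outlet or at the end, in percent of the substrate put in, Monday's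

- the stated concentrations are those of everything mixed, before any reaction; amounts are the same in each set-up
- the feed brings no volume worth counting
- run time (Thursday's): 30 min

Substrate is the limiting reagent, charged at a third of the reagent, so its balance is the one to write. With the first step alone, free catalyst waits for substrate the inverse of its rate constant times c(substrate), which is 1.86 s at the charge. The reagent step adds its own wait, 3.78 s, and the release adds 3.23 s. The sum, 8.86 s, is the turn time: the time one catalyst needs for one round, so that substrate falls at the charged catalyst divided by it. The sum may be used because the intermediates are short-lived, catalyst intermediate A halving in 2.6 s by the reagent step and catalyst intermediate B in 2.2 s by forward release alone.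

Held at its starting value, the turn time would carry Saturday's flask through its rounds in 14.8 min. But the rest of the scheme lengthens it. Product takes free catalyst back, which multiplies the substrate wait by one plus c(product)/K2, and substrate and reagent fall. With a tenth of the substrate left, the turn time in Saturday's flask is 57.5 s. Summing the turn time over the rounds, Saturday's flask reaches that point at 26.6 min. The remaining minutes leave 6.99% free, so about 93.0% has gone, of which up to 1.00% can sit on the catalyst.

If a quarter of the substrate stayed free in Monday's tank, the turn time there would be 25.8 s. Its average stay would then pay for 69.8% of the charge, less than the 75.0% supposed, so this reckoning places Monday's between those two figures. Thursday's and Sunday's, fed over 24.0 min, begin with one wait long, and are placed between Monday's and Saturday's.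

The forecast names Saturday's, with 82%, 79.5%, 92.5% and 73% in the order asked, on the ground that “The closed flask keeps both concentrations high throughout and comes out best”.

The simulation gives 82.3%, 79.1%, 92.5% and 72.8%, with Saturday's highest.

In Saturday's flask the reagent step and the release were running at 15.0 min, with product at 68.7% and catalyst intermediate B, the resting state, holding 49.5% of the catalyst. By 30.0 min substrate stood at 6.84%, reagent at 69.0% of its charge, and the readings put the turn time at 81.3 s, which is 9.18 times its starting value of 8.86 s. Monday's tank, read at 0.130 M of substrate, has a turn time of 24.5 s, so its average 30 min pays for 73.5% of the charge, and it holds 72.8% as product.

(The numbers are invented; the run is a simulation.)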